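Assumption: the SMILES decodes as methyl (5E,7Z,12R,14Z)-10-bromo-12-hydroxy-9-oxoprosta-5,7,10,14-tetraenoate. Prostanoid numbering (C1 = ester carbon) is used in the comments.

## Retrosynthetic overview

1. The target comes from its 12-O-TES ether by a final desilylation.
2. The only ring, the cyclopentenone, is formed last. C8–C9 and C6–C7 are cut together to give an acyclic (E)-α-bromoenoate/terminal alkyne and an (E)-alkenylboronate. This is the new Rh(I) cascade, and it sets 7Z.
3. The C10=C11 bond and the bromine come from an (E)-selective bromo-HWE on an α-silyloxy aldehyde.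
4. C13–C14 comes from opening an epoxide with 1-heptyne, and Lindlar reduction then gives 14Z.
5. C12 is set by Sharpless epoxidation of a 2-alkynyl allylic alcohol made from 2-bromoallyl alcohol and TIPS-acetylene.

## Route

**Step 1**
Reactants: 1, 2-bromoprop-2-en-1-ol; 2, (triisopropylsilyl)acetylene
Product: 3, 2-methylidene-4-(triisopropylsilyl)but-3-yn-1-ol
Conditions: PdCl2(PPh3)2 (2 mol %), CuI (4 mol %), i-Pr2NH, THF, rt
Reagents that add atoms: compound 2, C#C[Si](C(C)C)(C(C)C)C(C)C
Why: Sonogashira coupling of an unhindered vinyl bromide with a terminal alkyne tolerates the free alcohol and creates no stereocentre.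

**Step 2**
Reactants: 3
Product: 4, [(2S)-2-{(triisopropylsilyl)ethynyl}oxiran-2-yl]methanol
Conditions: Ti(Oi-Pr)4 (10 mol %), L-(+)-DIPT (12 mol %), t-BuOOH, 4 Å MS, CH2Cl2, −20 °C
Reagents that add atoms: tert-butyl hydroperoxide, CC(C)(C)OO
Why: Sharpless asymmetric epoxidation with L-(+)-tartrate delivers oxygen to the same face as in methallyl alcohol → (S)-2-methylglycidol, which sets the future C12 with the ethynyl arm as C8 and the CH2OH arm as C11.

**Step 3**
Reactants: 4; 5, hept-1-yne
Product: 6, (2S)-2-[(triisopropylsilyl)ethynyl]dec-4-yne-1,2-diol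
Conditions: 5 (3.5 equiv), n-BuLi (3.3 equiv), THF, −78 °C; BF3·OEt2 (3 equiv); then 4, −78 °C
Reagents that add atoms: hept-1-yne, CCCCCC#C
Why: Yamaguchi–Hirao alkynylation is an SN2 attack at the unsubstituted epoxide CH2, so the quaternary C–O bond is untouched (configuration retained), TIPS blocks SN2′ attack, and any Payne rearrangement of 4 is degenerate and regenerates the same enantiomer.

**Step 4**
Reactants: 6
Product: 7, (2S,4Z)-2-[(triisopropylsilyl)ethynyl]dec-4-ene-1,2-diol
Conditions: H2 (1 atm), Lindlar catalyst, quinoline, EtOAc, rt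
Reagents that add atoms: none
Why: Lindlar syn-semihydrogenation gives the 14Z alkene, and the TIPS-capped alkyne flanked by a quaternary carbon is too hindered to adsorb and be reduced.

**Step 5**
Reactants: 7
Product: 8, (2S,4Z)-2-ethynyldec-4-ene-1,2-diol
Conditions: TBAF, THF, 0 °C → rt
Reagents that add atoms: none
Why: Fluoride-mediated C–Si protodesilylation frees the terminal alkyne at a stage where no other silyl group or base-sensitive function is present.

**Step 6**
Reactants: 8
Product: 9, (2S,4Z)-2-ethynyl-1,2-bis(triethylsilyloxy)dec-4-ene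
Conditions: TESOTf (2.5 equiv), 2,6-lutidine, CH2Cl2, −78 → 0 °C
Reagents that add atoms: triethylsilyl triflate, CC[Si](CC)(CC)OS(=O)(=O)C(F)(F)F
Why: The silyl triflate is reactive enough to silylate both the primary and the hindered tertiary propargylic alcohol without affecting the stereocentre.

**Step 7**
Reactants: 9
Product: 10, (2S,4Z)-2-ethynyl-2-(triethylsilyloxy)dec-4-enal
Conditions: (COCl)2, DMSO, CH2Cl2, −78 → −40 °C; Et3N, → 0 °C
Reagents that add atoms: none
Why: Under Swern conditions a primary TES ether is cleaved and oxidised directly to the aldehyde while the tertiary TES ether survives, and the aldehyde has no α-H to epimerise.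

**Step 8**
Reactants: 11, methyl bis(2,2,2-trifluoroethyl)phosphonoacetate
Product: 12, methyl 2,2-dibromo-2-[bis(2,2,2-trifluoroethoxy)phosphoryl]acetate
Conditions: NaH (2.2 equiv), THF, 0 °C; Br2 (2.2 equiv), 0 °C → rt
Reagents that add atoms: bromine, BrBr
Why: Exhaustive electrophilic bromination of the active methylene avoids the mono/di mixtures that a 1:1 stoichiometry gives.

**Step 9**
Reactants: 12
Product: 13, methyl 2-bromo-2-[bis(2,2,2-trifluoroethoxy)phosphoryl]acetate (racemic, stereocentre irrelevant)
Conditions: SnCl2·2H2O (1.0 equiv), EtOH–H2O, 0 °C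
Reagents that add atoms: none
Why: Halophilic reductive monodebromination by Sn(II) gives a stabilised carbanion that is protonated, and it stops at the much less reducible monobromide.

**Step 10**
Reactants: 10; 13
Product: 14, methyl (2E,4R,6Z)-2-bromo-4-ethynyl-4-(triethylsilyloxy)dodeca-2,6-dienoate (ester cis to C12, Br trans)
Conditions: 13 (1.3 equiv), t-BuOK (1.25 equiv), 18-crown-6, THF, −78 °C; then 10, −78 → −40 °C
Reagents that add atoms: compound 13, COC(=O)C(Br)P(=O)(OCC(F)(F)F)OCC(F)(F)F
Why: This Still–Gennari-type Horner–Wadsworth–Emmons reaction of the bromophosphonate eliminates under kinetic control to place the ester cis to the aldehyde residue, giving the (E)-α-bromoacrylate, and C12 is not involved (its descriptor becomes R only through a CIP priority change).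

**Step 11**
Reactants: 15, methyl hex-5-ynoate; 16, pinacolborane
Product: 17, methyl (5E)-6-(4,4,5,5-tetramethyl-1,3,2-dioxaborolan-2-yl)hex-5-enoate
Conditions: Cp2Zr(H)Cl (5 mol %), Et3N (10 mol %), neat, 60 °C
Reagents that add atoms: pinacolborane, [H]B1OC(C)(C)C(C)(C)O1
Why: Zr-catalysed syn, anti-Markovnikov hydroboration of the terminal alkyne gives only the (E)-alkenylboronate (the future 5E) and tolerates the ester.

**Step 12 (key step, ring formation)**
Reactants: 14; 17
Product: 18, methyl (5E,7Z)-7-[(2R)-4-bromo-2-[(2Z)-oct-2-en-1-yl]-5-oxo-2-(triethylsilyloxy)cyclopent-3-en-1-ylidene]hept-5-enoate (12-O-TES bromoclavulone III)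
Conditions: [Rh(OMe)(cod)]2 (3 mol %), 17 (1.3 equiv), 4 Å MS, anhydrous 1,4-dioxane, 40 °C, 14 added by syringe pump over 4 h, dark
Reagents that add atoms: compound 17, COC(=O)CCC/C=C/B1OC(C)(C)C(C)(C)O1
Why: Proposed new method: in this Rh(I)-catalysed alkenylative cyclo-acylation, Rh–OMe transmetalates with 17 to an (E)-alkenyl-Rh(I) that adds syn across the terminal alkyne (carbon to the unhindered C7–H terminus, Rh to C8 beside the bulky oxygenated quaternary centre); the C8–Rh bond, held next to the cis-disposed, Br-activated ester by the (E)-enoate geometry, adds 5-exo to C9=O, and the Rh hemiketal alkoxide expels methoxide, giving the ketone and regenerating Rh–OMe (base- and water-free turnover, by-product MeO–Bpin); syn addition with retention therefore puts C6 and C9 cis (7Z), 5E is carried over from 17, C12 is untouched, and C10–Br survives because the cycle stays at Rh(I), which does not insert into vinyl bromides as Pd(0) or Ni(0) would; the closest known reaction type is the Rh(I)-catalysed arylative cyclisation of internal alkynes bearing tethered esters, ketones or aldehydes with arylboronic acids (carborhodation followed by intramolecular acylation), which has not been shown for terminal alkynes, alkenylboron donors or α-haloenoate acyl acceptors.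

**Step 13**
Reactants: 18
Product: 19, bromoclavulone III
Conditions: HF·pyridine, MeCN, 0 °C, amber flask
Reagents that add atoms: none
Why: Mild acidic fluoride desilylation cleaves the tertiary TES ether without base or nucleophile, so the methyl ester, the bromoenone, the light- and nucleophile-sensitive 7Z dienone and C12 (whose cation is destabilised by the enone) are preserved.

## Compound list

| No. | Name | SMILES | Role |
|---|---|---|---|
| 1 | 2-bromoprop-2-en-1-ol | OCC(Br)=C | starting material |
| 2 | (triisopropylsilyl)acetylene | C#C[Si](C(C)C)(C(C)C)C(C)C | starting material |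
| 3 | 2-methylidene-4-(triisopropylsilyl)but-3-yn-1-ol | OCC(=C)C#C[Si](C(C)C)(C(C)C)C(C)C | intermediate |
| 4 | [(2S)-2-{(triisopropylsilyl)ethynyl}oxiran-2-yl]methanol | OC[C@@]1(C#C[Si](C(C)C)(C(C)C)C(C)C)CO1 | intermediate |
| 5 | hept-1-yne | CCCCCC#C | starting material |
| 6 | (2S)-2-[(triisopropylsilyl)ethynyl]dec-4-yne-1,2-diol | CCCCCC#CC[C@@](O)(CO)C#C[Si](C(C)C)(C(C)C)C(C)C | intermediate |
| 7 | (2S,4Z)-2-[(triisopropylsilyl)ethynyl]dec-4-ene-1,2-diol | CCCCC/C=C\C[C@@](O)(CO)C#C[Si](C(C)C)(C(C)C)C(C)C | intermediate |
| 8 | (2S,4Z)-2-ethynyldec-4-ene-1,2-diol | CCCCC/C=C\C[C@@](O)(CO)C#C | intermediate |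
| 9 | (2S,4Z)-2-ethynyl-1,2-bis(triethylsilyloxy)dec-4-ene | CCCCC/C=C\C[C@@](O[Si](CC)(CC)CC)(CO[Si](CC)(CC)CC)C#C | intermediate |
| 10 | (2S,4Z)-2-ethynyl-2-(triethylsilyloxy)dec-4-enal | CCCCC/C=C\C[C@@](O[Si](CC)(CC)CC)(C=O)C#C | intermediate |
| 11 | methyl bis(2,2,2-trifluoroethyl)phosphonoacetate | COC(=O)CP(=O)(OCC(F)(F)F)OCC(F)(F)F | starting material |
| 12 | methyl 2,2-dibromo-2-[bis(2,2,2-trifluoroethoxy)phosphoryl]acetate | COC(=O)C(Br)(Br)P(=O)(OCC(F)(F)F)OCC(F)(F)F | intermediate |
| 13 | methyl 2-bromo-2-[bis(2,2,2-trifluoroethoxy)phosphoryl]acetate (racemic) | COC(=O)C(Br)P(=O)(OCC(F)(F)F)OCC(F)(F)F | intermediate |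
| 14 | methyl (2E,4R,6Z)-2-bromo-4-ethynyl-4-(triethylsilyloxy)dodeca-2,6-dienoate | CCCCC/C=C\C[C@@](O[Si](CC)(CC)CC)(/C=C(/Br)C(=O)OC)C#C | intermediate |
| 15 | methyl hex-5-ynoate | COC(=O)CCCC#C | starting material |
| 16 | pinacolborane | [H]B1OC(C)(C)C(C)(C)O1 | starting material |
| 17 | methyl (5E)-6-(pinacolboryl)hex-5-enoate | COC(=O)CCC/C=C/B1OC(C)(C)C(C)(C)O1 | intermediate |
| 18 | 12-O-triethylsilyl bromoclavulone III | CCCCC/C=C\C[C@@]1(O[Si](CC)(CC)CC)C=C(Br)C(=O)/C1=C\C=C\CCCC(=O)OC | intermediate |
| 19 | bromoclavulone III, (5E,7Z,12R,14Z) | CCCCC/C=C\C[C@@]1(O)C=C(Br)C(=O)/C1=C\C=C\CCCC(=O)OC | target |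

## Summary

Total step count: 13.
Longest linear sequence: 10 steps (1–7, 10, 12, 13).

### Three steps most likely to fail

1. **Step 12 (new Rh cascade).**
   - Risks: Rh-acetylide or vinylidene formation and oligomerisation of the terminal alkyne; 1,4-Rh shift or protodemetalation of the dienyl-Rh before acylation; over-addition to the product dienone.
   - Fallback (known chemistry, ring first):
     - Convert 10 to (S)-4-(triethylsilyloxy)-4-[(Z)-oct-2-enyl]cyclopent-2-enone. The sequence is Wittig methylenation of the CHO, Cy2BH hydroboration/oxidation of the ethynyl group to the C9 aldehyde, vinylMgBr addition, ring-closing metathesis and Dess–Martin oxidation.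
     - Install the bromine by alkaline H2O2 epoxidation followed by HBr opening and dehydration to the 2-bromoenone.
     - Attach the α chain by LDA aldol with methyl (E)-7-oxohept-5-enoate, then MsCl/Et3N elimination.
     - Separate 7Z from 7E by chromatography and recycle 7E by photoisomerisation.

2. **Step 2 (Sharpless epoxidation of the 2-alkynyl allylic alcohol).**
   - Risks: slow reaction of the conjugated alkene, reduced ee, and Ti-promoted opening of the propargylic epoxide.
   - Fallback: run the epoxidation on the mono-PMB ether of 2-methylidenepropane-1,3-diol, a well-behaved substrate class. Open that epoxide with heptynyllithium. Build the ethynyl group later from the CH2OPMB arm (DDQ, oxidation, Ohira–Bestmann). Choose the tartrate enantiomer according to which arm becomes C8.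

3. **Step 10 ((E)-selective bromo-HWE on a neopentyl-type aldehyde).**
   - Risks: low conversion or eroded E/Z selectivity.
   - Fallback:
     - Use an alkyne route on the TIPS-retained analogue of 10. Corey–Fuchs homologation and then n-BuLi/ClCO2Me give the ynoate.
     - Pd(0)/Bu3SnH syn-hydrostannation places the stannyl group α, with the ester cis to C12.
     - NBS bromodestannylation proceeds with retention of geometry.
     - AgF then releases the C8 terminal alkyne.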